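**Retrosynthetic overview**
1. Numbering (daucane): ring A (cyclopentane) is C1–C5 and ring B (cycloheptane) is C1, C5–C10. C1 is the quaternary fusion carbon and C15 its methyl, C2/C3 are CH2, C4 is the carbinol bearing isopropyl, C5 the fusion CH, C6 the acyloxy carbon, C7 CH2, C8 the methyl carbinol, C9 the secondary carbinol, C10 CH2. β is the face that carries C15.
2. Feature exploited: on ring A the C15 methyl at C1 and the tertiary hydroxyl at C4 both point β, and C5–H points α. C15 can therefore enter as a CH2 bridge laid across a C1=C5 alkene from the side of the allylic C4–OH, and be released later as CH3 with C5–H trans to it.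
3. Late stage: phenol ⇐ benzyl ether; trans C8/C9 diol ⇐ 8α,9α-epoxide ⇐ C8=C9; C6 ester ⇐ 6α-alcohol ⇐ C6 ketone; C1–CH3 and C5–H ⇐ reductive cleavage of C5–C15 in the cyclopropyl ketone.
4. Key and early disconnections: C1–C15 and C5–C15 (directed methylene transfer); C4–isopropyl (organocerium on the C4 enone); C8=C9 (ring-closing metathesis); C6–C7 (asymmetric methallylboration, the source of absolute configuration); C5–C6 (formylation); C1–C10 (allyl Grignard on the vinylogous ester of cyclopentane-1,3-dione).
5. Ring order: ring A is bought, ring B is closed by metathesis, and the cyclopropane is closed third and opened again two steps later.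

Key step: step 12

Remark on the chemistry: the C6 carbinol carried up to the key step is made 6β (R), opposite to the target, and is left unprotected in the key step. A 6α-oxygen substituent would send the isopropyl nucleophile to the β face of C4 (wrong C4 epimer). The 6β group sends it to the α face and then helps direct the carbenoid to the β face. This relay centre is erased in step 13 and rebuilt as 6α in step 15.
Assumption: all numbered starting materials and (+)-B-methoxydiisopinocampheylborane are taken as commercial.

**Step 1**
Reactants: 1 cyclopentane-1,3-dione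
Product: 2 3-ethoxycyclopent-2-en-1-one
Conditions: EtOH, p-TsOH (cat.), toluene, reflux, Dean–Stark
Reagents that add atoms: ethanol, CCO
Why: Acid-catalysed enol etherification of the enolised 1,3-diketone (vinylogous Fischer esterification) with azeotropic removal of water gives the vinylogous ester and so tells apart the future C1 (carbonyl carbon) and C4 (ethoxy-bearing carbon).

**Step 2**
Reactants: 2 3-ethoxycyclopent-2-en-1-one
Product: 3 2-bromo-3-ethoxycyclopent-2-en-1-one
Conditions: NBS, CH2Cl2, 0 °C to rt, dark
Reagents that add atoms: N-bromosuccinimide, O=C1CCC(=O)N1Br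
Why: Electrophilic bromination of the push–pull alkene occurs only at its nucleophilic α-carbon (future C5), the usual α-halogenation of vinylogous esters.

**Step 3**
Reactants: 3 2-bromo-3-ethoxycyclopent-2-en-1-one; 4 allylmagnesium bromide
Product: 6 3-allyl-2-bromocyclopent-2-en-1-one, via 1-allyl-2-bromo-3-ethoxycyclopent-2-en-1-ol 5 (not isolated)
Conditions: allylMgBr, THF, −78 to 0 °C; then 1 M HCl, 0 °C
Reagents that add atoms: allylmagnesium bromide, C=CC[Mg]Br; water, O
Why: Stork–Danheiser transposition, in which the Grignard reagent adds 1,2 to the carbonyl (C1–C10 bond) and cold dilute acid ionises tertiary allylic alcohol 5 and hydrolyses the enol ether, moving the ketone to C4 and leaving C1=C5 tetrasubstituted while the short cold acid contact keeps the allyl alkene out of conjugation.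

**Step 4**
Reactants: 6 3-allyl-2-bromocyclopent-2-en-1-one
Product: 7 7-allyl-6-bromo-1,4-dioxaspiro[4.4]non-6-ene
Conditions: TMSOCH2CH2OTMS, TMSOTf (cat.), CH2Cl2, −78 to −20 °C; then pyridine
Reagents that add atoms: 1,2-bis(trimethylsilyloxy)ethane, C[Si](C)(C)OCCO[Si](C)(C)C
Why: Noyori ketalisation works under aprotic conditions at low temperature, so the C4 ketone is masked without migration of C1=C5 or of the allyl alkene.

**Step 5**
Reactants: 7 7-allyl-6-bromo-1,4-dioxaspiro[4.4]non-6-ene; 8 N,N-dimethylformamide
Product: 10 7-allyl-1,4-dioxaspiro[4.4]non-6-ene-6-carbaldehyde, via 7-allyl-6-lithio-1,4-dioxaspiro[4.4]non-6-ene 9 (not isolated)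
Conditions: n-BuLi, THF, −78 °C; then DMF, −78 to 0 °C
Reagents that add atoms: N,N-dimethylformamide, CN(C)C=O
Why: Bromine–lithium exchange on the α-bromo enone ketal is faster at −78 °C than deprotonation of the doubly allylic C10–H, and Bouveault-type formylation of vinyllithium 9 forms the C5–C6 bond.

**Step 6**
Reactants: 10 7-allyl-1,4-dioxaspiro[4.4]non-6-ene-6-carbaldehyde; 11 2-methylallylmagnesium chloride
Product: 14 (1R)-1-(7-allyl-1,4-dioxaspiro[4.4]non-6-en-6-yl)-3-methylbut-3-en-1-ol (C6 R; 6β-OH), via B-(2-methylallyl)diisopinocampheylborane 12 (not isolated), via C6 diisopinocampheylborinate 13 (not isolated)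
Conditions: (+)-Ipc2BOMe [from (−)-α-pinene], 11, Et2O, −78 °C to rt; then 10, −78 °C; then 3 M NaOH, 30% H2O2, rt
Reagents that add atoms: 2-methylallylmagnesium chloride, C=C(C)C[Mg]Cl
Why: Brown asymmetric methallylboration through a closed chair Zimmerman–Traxler transition state, in which the isopinocampheyl groups from (−)-α-pinene expose the Re face of the aldehyde, so reagent control sets C6 as R while C6–C7 forms, and alkaline peroxide releases the alcohol from borinate 13.

**Step 7**
Reactants: 14 (1R)-homoallylic alcohol
Product: 15 tert-butyldimethylsilyl ether of 14 (C6 R)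
Conditions: TBSCl, imidazole, DMF, rt
Reagents that add atoms: tert-butyldimethylsilyl chloride, CC(C)(C)[Si](C)(C)Cl
Why: Imidazole-promoted silylation of the only hydroxyl installs the bulky group that will later shield the β face of C4, under conditions that leave the ketal untouched.

**Step 8**
Reactants: 15 silyl ether triene
Product: 16 ethylene ketal of (8R)-8-(tert-butyldimethylsilyloxy)-6-methyl-3,4,7,8-tetrahydroazulen-1(2H)-one (rings A and B; C1=C5; C8=C9; 6β-OTBS)
Conditions: second-generation Grubbs catalyst RuCl2(=CHPh)(PCy3)(H2IMes) (5 mol %), 1,4-benzoquinone (10 mol %), CH2Cl2 (2 mM), reflux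
Reagents that add atoms: none
Why: Ring-closing metathesis joins the allyl CH (C9) to the 1,1-disubstituted methallyl carbon (C8); both chains are held cis on C1=C5, which favours closure of seven-membered ring B, the tetrasubstituted alkene is inert, and benzoquinone suppresses ruthenium hydride isomerisation.

**Step 9**
Reactants: 16 bicyclic ketal
Product: 17 (8R)-8-(tert-butyldimethylsilyloxy)-6-methyl-3,4,7,8-tetrahydroazulen-1(2H)-one (C4 ketone; 6β-OTBS)
Conditions: PPTS (cat.), THF–H2O, 40 °C
Reagents that add atoms: water, O
Why: Mild acid hydrolysis frees the C4 enone because the allylic ketal ionises far more readily than the silyl ether is cleaved.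

**Step 10**
Reactants: 17 silyloxy dienone; 18 isopropylmagnesium chloride
Product: 20 (1R,8R)-8-(tert-butyldimethylsilyloxy)-1-isopropyl-6-methyl-1,2,3,4,7,8-hexahydroazulen-1-ol (4β-OH; 4α-isopropyl; 6β-OTBS), via isopropylcerium dichloride 19 (not isolated)
Conditions: i-PrMgCl, CeCl3 (anhydrous), THF, 0 then −78 °C; then 17, −78 °C
Reagents that add atoms: isopropylmagnesium chloride, CC(C)[Mg]Cl
Why: Imamoto-type organocerium 1,2-addition, in which the weakly basic oxophilic reagent 19 avoids enolisation, β-hydride reduction and 1,4-addition, and should attack C4 from the α face because the 6β-silyloxy group, pseudoaxial to escape the C4 carbonyl oxygen, covers the β face, so C4 is set as R.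

**Step 11**
Reactants: 20 silyloxy tertiary alcohol
Product: 21 (1R,8R)-1-isopropyl-6-methyl-1,2,3,4,7,8-hexahydroazulene-1,8-diol (4β,6β-diol; C1=C5; C8=C9)
Conditions: TBAF, THF, 0 °C to rt
Reagents that add atoms: none
Why: Fluoride-induced desilylation under non-acidic conditions frees the 6β-hydroxyl without ionising the tertiary allylic alcohol, which removes bulk from the face the carbenoid must use and turns it into a second directing group.

**Step 12**
Reactants: 21 4β,6β-diol diene; 22 diiodomethane
Product: 24 C1,C5-methano-bridged diol (C15H2 spans C1 and C5 on the β face; 4β-OH; 4α-isopropyl; 6β-OH; C8=C9), via C4-O-(iodomethyl)zinc alkoxide 23 (not isolated)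
Conditions: Et2Zn (3.5 equiv), CH2I2 (3.5 equiv), CH2Cl2, −20 to 0 °C
Reagents that add atoms: diiodomethane, ICI
Why: Et2Zn turns both hydroxyls into zinc alkoxides and exchange with CH2I2 places an iodomethylzinc unit on the C4 oxygen (23), from which CH2 passes to C1=C5 through the concerted butterfly transition state of the Furukawa-modified Simmons–Smith reaction, so C1–C15 and C5–C15 form together. The closest known reaction type is the hydroxyl-directed cyclopropanation of ring-fusion tetrasubstituted allylic alcohols to propellane carbinols, as used for angular methylation. The three-membered ring closes by suprafacial (2+1) addition of the carbenoid carbon to both alkene carbons, so it is necessarily cis-fused to rings A and B. Both new stereocentres, C1 and C5, are fixed by the β-oriented C4–O–Zn tether, which can reach only the β face, and the β C6 alkoxide, allylic to the same alkene, directs in the same sense. Facial selectivity is thus secured by two matched allylic alkoxides, and the α-isopropyl group also closes the opposite face next to C5. Chemoselectivity over C8=C9 is needed and rests on the doubly allylic activation and higher nucleophilicity of the tetrasubstituted alkene compared with a merely homoallylic trisubstituted one, helped by a limited charge of carbenoid at low temperature.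

**Step 13**
Reactants: 24 cyclopropane diol
Product: 25 C1,C5-methano-bridged 4β-hydroxy C6 ketone (cyclopropyl ketone; C8=C9)
Conditions: tetrapropylammonium perruthenate n-Pr4N[RuO4] (5 mol %), NMO, 4 Å MS, CH2Cl2, rt
Reagents that add atoms: none
Why: Ley–Griffith oxidation under neutral conditions converts only the secondary C6 carbinol (the tertiary C4–OH cannot react and no acid is present to open the cyclopropylcarbinyl system), which erases the relay centre and conjugates the carbonyl with the cyclopropane.

**Step 14**
Reactants: 25 cyclopropyl ketone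
Product: 27 4β-hydroxydauc-8-en-6-one (1β-methyl; 5α-H; trans-fused), via dilithium alkoxide enolate 26 (not isolated)
Conditions: Li (2.5 equiv), NH3(l)–THF, −78 °C; then solid NH4Cl
Reagents that add atoms: none
Why: Dissolving-metal cleavage of a conjugated cyclopropyl ketone, in which the ketyl breaks the C5–C15 bond that overlaps with the carbonyl π system (rupture of the central C1–C5 bond would need a bridgehead enolate in a bicyclo[5.3.1] frame), the C15 carbanion takes the C4–OH proton to become the C1 methyl, and protonation of enolate 26 at C5 should give the 5α-H ketone, which is also the more stable epimer because C6 then lies anti to the α-isopropyl group and accepts a hydrogen bond from C4–OH.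

**Step 15**
Reactants: 27 β-hydroxy ketone
Product: 28 dauc-8-ene-4β,6α-diol (jaeschkeanadiol)
Conditions: Me4NBH(OAc)3, MeCN–AcOH, −20 °C
Reagents that add atoms: none
Why: Evans–Saksena hydroxyl-directed reduction, in which ligand exchange binds the borohydride to the 4β-oxygen (the α side of C4 is blocked by isopropyl), so hydride is delivered intramolecularly to the β face of C6 and should give the equatorial 6α-alcohol (C6 S).

**Step 16**
Reactants: 28 dauc-8-ene-4β,6α-diol; 29 4-(benzyloxy)benzoic acid
Product: 30 4β-hydroxydauc-8-en-6α-yl 4-(benzyloxy)benzoate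
Conditions: DCC, DMAP, CH2Cl2, rt
Reagents that add atoms: 4-(benzyloxy)benzoic acid, O=C(O)c1ccc(OCc2ccccc2)cc1
Why: Steglich esterification acylates only the secondary 6α-hydroxyl, since the tertiary C4–OH is inert to the DMAP-activated acyl donor and the benzyl ether keeps the phenol out of the reaction.

**Step 17**
Reactants: 30 benzyl-protected ester alkene
Product: 31 8α,9α-epoxy-4β-hydroxydaucan-6α-yl 4-(benzyloxy)benzoate
Conditions: m-CPBA, CH2Cl2, 0 °C
Reagents that add atoms: 3-chloroperoxybenzoic acid, O=C(OO)c1cccc(Cl)c1
Why: Prilezhaev epoxidation of the only alkene, for which the trans-fused chair-like ring B places C1, C5, C6 and the axial β-methyl on C1 over the β face of C8=C9, so the peracid should add from the open α face and set C8 and C9.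

**Step 18**
Reactants: 31 α-epoxide
Product: 32 4β,8β,9α-trihydroxydaucan-6α-yl 4-(benzyloxy)benzoate
Conditions: HClO4 (cat.), THF–H2O, 0 °C
Reagents that add atoms: water, O
Why: Acid-catalysed epoxide hydrolysis of borderline SN2 character, in which water attacks the protonated epoxide from the β face with inversion at tertiary C8 (it carries most of the positive charge and lies farther from the axial C1 methyl than C9) while C9–O is retained, giving the trans 8β,9α-diol, and cold dilute acid in excess water spares the ester, the benzyl ether and the C4–OH.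

**Step 19**
Reactants: 32 benzyl-protected triol ester
Product: 33 4β,8β,9α-trihydroxydaucan-6α-yl 4-hydroxybenzoate (CNP0197754.1)
Conditions: H2 (1 atm), Pd/C, EtOAc, rt
Reagents that add atoms: none
Why: Catalytic hydrogenolysis cleaves only the benzylic C–O bond of the aryl benzyl ether, since no alkene is left and the alkyl benzoate, the alcohols and all stereocentres are inert.

**Compound list**
1 | cyclopentane-1,3-dione | O=C1CCC(=O)C1 | starting material
2 | 3-ethoxycyclopent-2-en-1-one | CCOC1=CC(=O)CC1 | intermediate
3 | 2-bromo-3-ethoxycyclopent-2-en-1-one | CCOC1=C(Br)C(=O)CC1 | intermediate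
4 | allylmagnesium bromide | C=CC[Mg]Br | starting material
5 | 1-allyl-2-bromo-3-ethoxycyclopent-2-en-1-ol (racemic; centre lost in the same flask) | CCOC1=C(Br)C(O)(CC=C)CC1 | intermediate
6 | 3-allyl-2-bromocyclopent-2-en-1-one | C=CCC1=C(Br)C(=O)CC1 | intermediate
7 | 7-allyl-6-bromo-1,4-dioxaspiro[4.4]non-6-ene | C=CCC1=C(Br)C2(CC1)OCCO2 | intermediate
8 | N,N-dimethylformamide | CN(C)C=O | starting material
9 | 7-allyl-6-lithio-1,4-dioxaspiro[4.4]non-6-ene | C=CCC1=C([Li])C2(CC1)OCCO2 | intermediate
10 | 7-allyl-1,4-dioxaspiro[4.4]non-6-ene-6-carbaldehyde | C=CCC1=C(C=O)C2(CC1)OCCO2 | intermediate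
11 | 2-methylallylmagnesium chloride | C=C(C)C[Mg]Cl | starting material
12 | B-(2-methylallyl)diisopinocampheylborane from (−)-α-pinene | C=C(C)CB([C@H]1C[C@H]2C[C@@H]([C@@H]1C)C2(C)C)[C@H]1C[C@H]2C[C@@H]([C@@H]1C)C2(C)C | intermediate
13 | diisopinocampheylborinate of the C6 alkoxide | C=CCC1=C([C@H](OB([C@H]3C[C@H]4C[C@@H]([C@@H]3C)C4(C)C)[C@H]3C[C@H]4C[C@@H]([C@@H]3C)C4(C)C)CC(C)=C)C2(CC1)OCCO2 | intermediate
14 | (1R)-1-(7-allyl-1,4-dioxaspiro[4.4]non-6-en-6-yl)-3-methylbut-3-en-1-ol | C=CCC1=C([C@H](O)CC(C)=C)C2(CC1)OCCO2 | intermediate
15 | tert-butyldimethylsilyl ether of 14 | C=CCC1=C([C@H](O[Si](C)(C)C(C)(C)C)CC(C)=C)C2(CC1)OCCO2 | intermediate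
16 | ethylene ketal of 17 | CC1=CCC2=C([C@H](O[Si](C)(C)C(C)(C)C)C1)C1(CC2)OCCO1 | intermediate
17 | (8R)-8-(tert-butyldimethylsilyloxy)-6-methyl-3,4,7,8-tetrahydroazulen-1(2H)-one | CC1=CCC2=C([C@H](O[Si](C)(C)C(C)(C)C)C1)C(=O)CC2 | intermediate
18 | isopropylmagnesium chloride | CC(C)[Mg]Cl | starting material
19 | isopropylcerium dichloride | CC(C)[Ce](Cl)Cl | intermediate
20 | (1R,8R)-8-(tert-butyldimethylsilyloxy)-1-isopropyl-6-methyl-1,2,3,4,7,8-hexahydroazulen-1-ol | CC(C)[C@]1(O)CCC2=C1[C@H](O[Si](C)(C)C(C)(C)C)CC(C)=CC2 | intermediate
21 | (1R,8R)-1-isopropyl-6-methyl-1,2,3,4,7,8-hexahydroazulene-1,8-diol (key-step precursor) | CC(C)[C@]1(O)CCC2=C1[C@H](O)CC(C)=CC2 | intermediate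
22 | diiodomethane | ICI | starting material
23 | zinc alkoxide of 21 with iodomethylzinc on the C4 oxygen and ethylzinc on the C6 oxygen | CC(C)[C@]1(O[Zn]CI)CCC2=C1[C@H](O[Zn]CC)CC(C)=CC2 | intermediate
24 | C1,C5-methano-bridged 4β,6β-diol (key-step product) | CC(C)[C@]1(O)CC[C@]23C[C@]31[C@H](O)CC(C)=CC2 | intermediate
25 | C1,C5-methano-bridged 4β-hydroxy C6 ketone | CC(C)[C@]1(O)CC[C@]23C[C@]31C(=O)CC(C)=CC2 | intermediate
26 | dilithium C4 alkoxide C5=C6 enolate | CC(C)[C@]1(O[Li])CC[C@]2(C)CC=C(C)CC(O[Li])=C21 | intermediate
27 | 4β-hydroxydauc-8-en-6-one (1β-methyl, 5α-H) | CC(C)[C@]1(O)CC[C@]2(C)CC=C(C)CC(=O)[C@H]21 | intermediate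
28 | dauc-8-ene-4β,6α-diol (jaeschkeanadiol) | CC(C)[C@]1(O)CC[C@]2(C)CC=C(C)C[C@H](O)[C@H]21 | intermediate
29 | 4-(benzyloxy)benzoic acid | O=C(O)c1ccc(OCc2ccccc2)cc1 | starting material
30 | 4β-hydroxydauc-8-en-6α-yl 4-(benzyloxy)benzoate | CC(C)[C@]1(O)CC[C@]2(C)CC=C(C)C[C@H](OC(=O)c3ccc(OCc4ccccc4)cc3)[C@H]21 | intermediate
31 | 8α,9α-epoxy-4β-hydroxydaucan-6α-yl 4-(benzyloxy)benzoate | CC(C)[C@]1(O)CC[C@]2(C)C[C@@H]3O[C@]3(C)C[C@H](OC(=O)c4ccc(OCc5ccccc5)cc4)[C@H]21 | intermediate
32 | 4β,8β,9α-trihydroxydaucan-6α-yl 4-(benzyloxy)benzoate | CC(C)[C@]1(O)CC[C@]2(C)C[C@H](O)[C@@](C)(O)C[C@H](OC(=O)c3ccc(OCc4ccccc4)cc3)[C@H]21 | intermediate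
33 | 4β,8β,9α-trihydroxydaucan-6α-yl 4-hydroxybenzoate (CNP0197754.1) | CC(C)[C@]1(O)CC[C@]2(C)C[C@H](O)[C@@](C)(O)C[C@H](OC(=O)c3ccc(O)cc3)[C@H]21 | target

**Total step count:** 19. **Longest linear sequence:** 19 steps from cyclopentane-1,3-dione.

**Steps most likely to fail**

**Step 12 (key step).**
- What may go wrong: methylene transfer to the crowded tetrasubstituted C1=C5 alkene may be slow. Attack on C8=C9 assisted by the C6 alkoxide, O-methylation, or Lewis-acid ionisation of the tertiary allylic alkoxide could then take over.
- Fallback: C15 is brought in as a nucleophilic methyl group instead of an electrophilic methylene. Setting out from 21, MnO2 in CH2Cl2 should oxidise only the secondary allylic C6 hydroxyl to 4β-hydroxy-4α-isopropyl-8-methylhydroazulene-1(5),8-dien-6-one F1. Excess Me2CuLi in Et2O (the first equivalent is consumed by the C4 hydroxyl) should then add methyl 1,4 to C1 from the β face, away from the α-isopropyl group and next to the alkoxide. This leads to the same alkoxide enolate as 26, and an NH4Cl quench brings the sequence back to the route at 27.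

**Step 10.**
- What may go wrong: the facial bias may be weak if the silyl group turns away from the carbonyl, and deprotonation at the doubly allylic C10–H may compete.
- Fallback: chelate control replaces steric shielding. Setting out from 17, HF·pyridine in THF should give (8R)-8-hydroxy-6-methyl-3,4,7,8-tetrahydroazulen-1(2H)-one F2. The first equivalent of i-PrMgCl/CeCl3 converts it into a metal alkoxide that chelates the C4 carbonyl in a six-membered ring. The C6–O bond then lies in the enone plane, C7 tilts to the β face and only C6–H points α. A further equivalent should therefore attack from the α face. Aqueous work-up gives the diol directly, and the sequence rejoins the route at 21 without passing through 20.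

**Step 14.**
- What may go wrong: cleavage of the central C1–C5 bond instead of C5–C15, over-reduction of the ketone, or base-induced drift of C8=C9 into conjugation with C6.
- Fallback: a polar, nucleophile-controlled opening followed by radical dehalogenation. Setting out from 25, excess Et2AlI in CH2Cl2 at 0 °C should first form the C4 aluminium alkoxide, which chelates and activates the C6 carbonyl. Iodide then attacks the unhindered C15H2 in SN2 fashion, and only the C5–C15 bond can break because it alone feeds the enolate. Protonation gives 15-iodo-4β-hydroxydauc-8-en-6-one F3. Bu3SnH with AIBN in toluene at 80 °C should replace iodine by hydrogen and return to the route at 27.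

**Further compounds**
F1 | step 12 | 4β-hydroxy-4α-isopropyl-8-methylhydroazulene-1(5),8-dien-6-one (daucane numbering) | CC(C)[C@]1(O)CCC2=C1C(=O)CC(C)=CC2
F2 | step 10 | (8R)-8-hydroxy-6-methyl-3,4,7,8-tetrahydroazulen-1(2H)-one | CC1=CCC2=C([C@H](O)C1)C(=O)CC2
F3 | step 14 | 15-iodo-4β-hydroxydauc-8-en-6-one (5α-H) | CC(C)[C@]1(O)CC[C@]2(CI)CC=C(C)CC(=O)[C@H]21
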